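**Retrosynthetic overview**

1. Target 16 comes from 2-ethoxy-5-isopropoxy quinone 15 by hydrolysis of its two vinylogous esters; the side chain with its E-alkene is already complete.
2. The quinone ring of 15 is closed in one annulation: alkoxyalkyne 9 inserts into maleoylcobalt complex 14, forming C1–C2 and C3–C4 together (quinone numbering: C1=O, C2–O, C3–side chain, C4=O, C5–O, C6–H).
3. Enabling feature: the carbonyl carbons C1 and C4 are joined through the cis C5(O)=C6(H) unit, so C4–C5–C6–C1 is a maleoyl unit, i.e. a 3-alkoxycyclobutene-1,2-dione (12) opened between its two carbonyl carbons. The remaining pair C2(O)=C3(alkyl) is at the oxidation level of an alkoxyalkyne.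
4. Ynol ether 9 comes from lithium ethoxyacetylide and iodide 6. Iodide 6 comes from a copper-catalysed sp3–sp3 coupling of the Grignard reagent of (E)-1-bromodec-5-ene with 1,9-dibromononane; the E-alkene is bought in 1 and never touched.
5. Ring order: the four-membered ring is bought (squarate 10 → 12), cobalt expands it to the five-membered cobaltacycle (step 6), and alkyne insertion gives the six-membered quinone ring (step 7).

Key step: step 7

Remark: the target is treated as the 2,5-dihydroxy-1,4-benzoquinone tautomer drawn in its SMILES, and the E-alkene is its only stereo-element. In the SMILES of the cobalt complexes, dative bonds are written as charge-separated single bonds.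

**Route**

Step 1
Reactants: 1 (E)-dec-5-en-1-ol
Product: 2 (E)-1-bromodec-5-ene
Conditions: CBr4, PPh3, CH2Cl2, 0 °C → 25 °C
Reagents that add atoms: carbon tetrabromide, BrC(Br)(Br)Br
Why: The Appel reaction converts the primary alcohol to the bromide by SN2 displacement of an alkoxyphosphonium ion under neutral conditions that leave the remote E-alkene untouched.

Step 2
Reactants: 2 (E)-1-bromodec-5-ene; 3 1,9-dibromononane
Product: 5 (E)-1-bromononadec-14-ene, via decenylmagnesium bromide 4 (not isolated)
Conditions: Mg, THF, 40 °C; then added to 3 (3 equiv), Li2CuCl4 (3 mol %), THF, −10 °C → 25 °C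
Reagents that add atoms: magnesium, [Mg] (enters intermediate 4 only; product 5 holds atoms of 2 and 3 alone)
Why: The Li2CuCl4-catalysed alkyl–alkyl cross-coupling of a primary Grignard reagent with a primary bromide is reliable, the excess of the symmetrical dibromide favours monosubstitution, and the E-alkene is a spectator.

Step 3
Reactants: 5 (E)-1-bromononadec-14-ene
Product: 6 (E)-1-iodononadec-14-ene
Conditions: NaI, acetone, reflux
Reagents that add atoms: sodium iodide, [Na+].[I-]
Why: The Finkelstein exchange, driven by precipitation of NaBr, gives the more reactive iodide needed for the acetylide alkylation.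

Step 4
Reactants: 6 (E)-1-iodononadec-14-ene; 7 ethoxyethyne
Product: 9 (E)-1-ethoxyhenicos-16-en-1-yne, via lithium ethoxyacetylide 8 (not isolated)
Conditions: n-BuLi, THF, −78 °C; then 6, HMPA, −78 °C → 25 °C; purification on Et3N-deactivated SiO2
Reagents that add atoms: n-butyllithium, [Li]CCCC (its lithium enters intermediate 8 only)
Why: SN2 alkylation of a lithium alkoxyacetylide with a primary iodide in THF/HMPA is the standard entry to 1-alkoxy-1-alkynes, and the basic conditions preserve both the ynol ether and the alkene.

Step 5
Reactants: 10 diisopropyl squarate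
Product: 12 3-(propan-2-yloxy)cyclobut-3-ene-1,2-dione, via hydroxycyclobutenone 11 (not isolated)
Conditions: LiAlH(OtBu)3, THF, −78 °C → −20 °C, then H2O; crude 11, conc. HCl (cat.), CH2Cl2, 25 °C
Reagents that add atoms: water, O (its oxygen becomes the new carbonyl oxygen; the water lost on ionisation of 11 balances it)
Why: Selective 1,2-monoreduction of the squarate by the bulky hydride, then acid-induced ionisation of the hydroxyl group and hydrolysis of the alkoxy-stabilised allyl cation, is the hydride variant of the usual squarate-to-cyclobutenedione addition/rearrangement sequence.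

Step 6
Reactants: 12 3-(propan-2-yloxy)cyclobut-3-ene-1,2-dione
Product: 14 chloro(dimethylglyoxime)(pyridine)cobalt 2-isopropoxymaleoyl complex, via bis(triphenylphosphine) maleoylcobalt chloride 13 (not isolated)
Conditions: ClCo(PPh3)3 (1.05 equiv), benzene, 25 °C, Ar; then dimethylglyoxime (1.1 equiv), pyridine, 25 °C
Reagents that add atoms: chlorotris(triphenylphosphine)cobalt ClCo(PPh3)3, Cl[Co-3]([P+](c1ccccc1)(c1ccccc1)c1ccccc1)([P+](c1ccccc1)(c1ccccc1)c1ccccc1)[P+](c1ccccc1)(c1ccccc1)c1ccccc1; dimethylglyoxime, CC(=NO)C(C)=NO; pyridine, c1ccncc1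
Why: Oxidative addition of the monovalent cobalt of ClCo(PPh3)3 into the strained bond between the two carbonyl carbons of a cyclobutenedione gives the cobaltacyclopentenedione (maleoylcobalt) complex, and exchange of the phosphines for dimethylglyoxime and pyridine gives the labile form of such complexes that reacts with alkynes.

Step 7
Reactants: 14 chloro(dimethylglyoxime)(pyridine)cobalt 2-isopropoxymaleoyl complex; 9 (E)-1-ethoxyhenicos-16-en-1-yne
Product: 15 2-ethoxy-3-[(14E)-nonadec-14-en-1-yl]-5-(propan-2-yloxy)cyclohexa-2,5-diene-1,4-dione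
Conditions: 9 (1.3 equiv), ClCH2CH2Cl, 70 °C, Ar, no Lewis acid; then air, filtration through Et3N-deactivated SiO2
Reagents that add atoms: none
Why: Loss of pyridine from trivalent cobalt in 14 opens a site for π-coordination of ynol ether 9; migratory insertion should then join the alkyl-bearing, nucleophilic carbon of the ynol ether to the acyl carbon next to the isopropoxy-bearing carbon and place cobalt on the ethoxy-bearing carbon, and C–C reductive elimination from the seven-membered cobaltacycle joins that carbon to the second acyl carbon and releases monovalent cobalt. The closest known reaction type is the benzoquinone synthesis by alkyne insertion into maleoylcobalt and phthaloylcobalt complexes made from cyclobutenediones, applied here to a semisquarate-derived complex and an alkoxyalkyne. The six-membered quinone ring is closed as a formal [4+2] annulation of the four-carbon maleoyl unit with the two alkyne carbons, the closing event being acyl–vinyl reductive elimination at cobalt. No stereocentre is formed, and the isolated E-alkene should neither insert nor isomerise, so its geometry is kept. The step needs regioselectivity (alkoxy groups para, at C2 and C5), which rests on matched polarisation: the acyl next to the C–O carbon is cross-conjugated and the more electrophilic, the other acyl is a vinylogous ester and the poorer migrating group, and the ynol ether is strongly polarised. No Lewis acid is added because activation of the vinylogous ester carbonyl could reverse this preference, and 70 °C lies below the temperature at which ethyl ynol ethers lose ethene.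

Step 8
Reactants: 15 2-ethoxy-3-[(14E)-nonadec-14-en-1-yl]-5-(propan-2-yloxy)cyclohexa-2,5-diene-1,4-dione
Product: 16 2,5-dihydroxy-3-[(14E)-nonadec-14-en-1-yl]cyclohexa-2,5-diene-1,4-dione
Conditions: NaOH (2 M aq), EtOH, 25 → 50 °C, Ar; then HCl (2 M aq) to pH 2
Reagents that add atoms: sodium hydroxide, [Na+].[OH-] (hydroxide oxygen at C2 and C5)
Why: Addition–elimination of hydroxide at the two vinylogous ester carbons of a 2,5-dialkoxyquinone is the usual last step of 2,5-dihydroxy-3-alkylbenzoquinone syntheses, and the isolated E-alkene is inert to it.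

**Compound list**

1 | (E)-dec-5-en-1-ol | CCCC/C=C/CCCCO | starting material
2 | (E)-1-bromodec-5-ene | CCCC/C=C/CCCCBr | intermediate
3 | 1,9-dibromononane | BrCCCCCCCCCBr | starting material
4 | (E)-dec-5-en-1-ylmagnesium bromide | CCCC/C=C/CCCC[Mg]Br | intermediate
5 | (E)-1-bromononadec-14-ene | CCCC/C=C/CCCCCCCCCCCCCBr | intermediate
6 | (E)-1-iodononadec-14-ene | CCCC/C=C/CCCCCCCCCCCCCI | intermediate
7 | ethoxyethyne (ethoxyacetylene) | C#COCC | starting material
8 | lithium ethoxyacetylide | [Li]C#COCC | intermediate
9 | (E)-1-ethoxyhenicos-16-en-1-yne | CCCC/C=C/CCCCCCCCCCCCCC#COCC | intermediate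
10 | diisopropyl squarate, 3,4-di(propan-2-yloxy)cyclobut-3-ene-1,2-dione | CC(C)OC1=C(OC(C)C)C(=O)C1=O | starting material
11 | 4-hydroxy-2,3-di(propan-2-yloxy)cyclobut-2-en-1-one (racemic) | CC(C)OC1=C(OC(C)C)C(O)C1=O | intermediate
12 | 3-(propan-2-yloxy)cyclobut-3-ene-1,2-dione | CC(C)OC1=CC(=O)C1=O | intermediate
13 | chlorobis(triphenylphosphine)cobalt 2-isopropoxymaleoyl complex (3-isopropoxy-1-cobaltacyclopent-3-ene-2,5-dione, trivalent cobalt carrying Cl and two PPh3) | O=C1C=C(OC(C)C)C(=O)[Co-2]1(Cl)([P+](c2ccccc2)(c2ccccc2)c2ccccc2)[P+](c2ccccc2)(c2ccccc2)c2ccccc2 | intermediate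
14 | chloro(dimethylglyoxime)(pyridine)cobalt 2-isopropoxymaleoyl complex (same cobaltacycle, trivalent cobalt carrying Cl, pyridine and N,N'-chelating neutral dimethylglyoxime) | O=C1C=C(OC(C)C)C(=O)[Co-3]12(Cl)([n+]3ccccc3)[N+](O)=C(C)C(C)=[N+]2O | intermediate
15 | 2-ethoxy-3-[(14E)-nonadec-14-en-1-yl]-5-(propan-2-yloxy)cyclohexa-2,5-diene-1,4-dione | CCCC/C=C/CCCCCCCCCCCCCC1=C(OCC)C(=O)C=C(OC(C)C)C1=O | intermediate
16 | 2,5-dihydroxy-3-[(14E)-nonadec-14-en-1-yl]cyclohexa-2,5-diene-1,4-dione | CCCC/C=C/CCCCCCCCCCCCCC1=C(O)C(=O)C=C(O)C1=O | target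

**Step count**

Total steps: 8. Longest linear sequence: 6 steps (steps 1, 2, 3, 4, 7, 8); the cobalt branch (steps 5, 6) joins at step 7.

**Steps most likely to fail**

1. Step 7. The insertion may proceed with mixed or reversed orientation, placing the two alkoxy groups meta instead of para. The ynol ether may also be protonated and hydrated by the acidic oxime hydroxyl groups of coordinated dimethylglyoxime before it inserts. The fallback gives up the annulation and builds the ring from a bought arene; it sets out from iodide 6 and comes back to the route at target 16. Commercial 1,2,4,5-tetramethoxybenzene is lithiated with n-BuLi/TMEDA in THF at 0 °C at the position flanked by two methoxy groups, giving 2,3,5,6-tetramethoxyphenyllithium F1. Alkylation of F1 with 6 gives 1,2,4,5-tetramethoxy-3-[(14E)-nonadec-14-en-1-yl]benzene F2. Oxidative demethylation with (NH4)2Ce(NO3)6 in MeCN/H2O at 0 °C should give 2,5-dimethoxy-3-[(14E)-nonadec-14-en-1-yl]cyclohexa-2,5-diene-1,4-dione F3, and hydrolysis of F3 under the conditions of step 8 gives 16.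

2. Step 4. The SN2 alkylation of the weakly nucleophilic alkoxyacetylide may be slow, with competing E2 elimination of the iodide, decomposition of the acetylide on warming, and hydration of the product on silica. The fallback makes the electron-rich alkyne by oxidation of an ordinary acetylide instead of alkylation of an oxygenated one; it sets out from iodide 6 and comes back at target 16. Iodide 6 is alkylated with LiC≡CH·H2NCH2CH2NH2 in DMSO to give (E)-henicos-16-en-1-yne F4. Deprotonation with n-BuLi gives its lithium acetylide F5, and oxidation with LiOOtBu (from t-BuOOH and LiN(SiMe3)2) in THF at −78 → 0 °C gives the lithium ynolate F6. O-Silylation with triisopropylsilyl triflate gives triisopropyl{[(E)-henicos-16-en-1-yn-1-yl]oxy}silane F7. F7 takes the place of 9 under the conditions of step 7 to give 3-[(14E)-nonadec-14-en-1-yl]-5-(propan-2-yloxy)-2-[(triisopropylsilyl)oxy]cyclohexa-2,5-diene-1,4-dione F8, and the conditions of step 8 cleave both the silyl ether and the isopropyl ether to give 16.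

3. Step 2. Coupling may occur at both ends of the dibromide or as Wurtz homocoupling, and radical 5-exo cyclisation at the magnesium surface may contaminate the Grignard reagent of the hex-5-enyl-type bromide. The fallback reverses the roles of the partners and replaces statistical monosubstitution by a protected, monofunctional C9 nucleophile; it sets out from bromide 2 and comes back at iodide 6. Commercial 9-bromononan-1-ol is protected with dihydropyran and pyridinium p-toluenesulfonate to give 2-[(9-bromononyl)oxy]oxane F9. Its Grignard reagent, [9-(oxan-2-yloxy)nonyl]magnesium bromide F10 (Mg, THF), is coupled with 2 as the electrophile (Li2CuCl4 cat., THF, −10 °C) to give 2-{[(14E)-nonadec-14-en-1-yl]oxy}oxane F11. Methanolysis (TsOH, MeOH) gives (E)-nonadec-14-en-1-ol F12, and PPh3, I2 and imidazole in CH2Cl2 convert F12 directly into 6.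

**Further compounds**

F1 | step 7 | 2,3,5,6-tetramethoxyphenyllithium | [Li]c1c(OC)c(OC)cc(OC)c1OC
F2 | step 7 | 1,2,4,5-tetramethoxy-3-[(14E)-nonadec-14-en-1-yl]benzene | COc1cc(OC)c(OC)c(CCCCCCCCCCCCC/C=C/CCCC)c1OC
F3 | step 7 | 2,5-dimethoxy-3-[(14E)-nonadec-14-en-1-yl]cyclohexa-2,5-diene-1,4-dione | CCCC/C=C/CCCCCCCCCCCCCC1=C(OC)C(=O)C=C(OC)C1=O
F4 | step 4 | (E)-henicos-16-en-1-yne | CCCC/C=C/CCCCCCCCCCCCCC#C
F5 | step 4 | lithium (E)-henicos-16-en-1-yn-1-ide | CCCC/C=C/CCCCCCCCCCCCCC#C[Li]
F6 | step 4 | lithium (E)-henicos-16-en-1-yn-1-olate | CCCC/C=C/CCCCCCCCCCCCCC#CO[Li]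
F7 | step 4 | triisopropyl{[(E)-henicos-16-en-1-yn-1-yl]oxy}silane | CCCC/C=C/CCCCCCCCCCCCCC#CO[Si](C(C)C)(C(C)C)C(C)C
F8 | step 4 | 3-[(14E)-nonadec-14-en-1-yl]-5-(propan-2-yloxy)-2-[(triisopropylsilyl)oxy]cyclohexa-2,5-diene-1,4-dione | CCCC/C=C/CCCCCCCCCCCCCC1=C(O[Si](C(C)C)(C(C)C)C(C)C)C(=O)C=C(OC(C)C)C1=O
F9 | step 2 | 2-[(9-bromononyl)oxy]oxane | BrCCCCCCCCCOC1CCCCO1
F10 | step 2 | [9-(oxan-2-yloxy)nonyl]magnesium bromide | Br[Mg]CCCCCCCCCOC1CCCCO1
F11 | step 2 | 2-{[(14E)-nonadec-14-en-1-yl]oxy}oxane | CCCC/C=C/CCCCCCCCCCCCCOC1CCCCO1
F12 | step 2 | (E)-nonadec-14-en-1-ol | CCCC/C=C/CCCCCCCCCCCCCO
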